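**Retrosynthetic overview**
- The C-7 hydroxyl is installed last by α'-hydroxylation of the dienone ester; the ester bond is cut to a bicyclic dienone alcohol and (2E,4E,6S)-6-hydroxy-6-methylocta-2,4-dienoic acid.
- The dienone alcohol comes from γ,δ-dehydrogenation of a hydroxy octalone, itself made by Robinson annulation (ring A) of 4-hydroxy-2,3-dimethylcyclohexanone with methyl vinyl ketone.
- That hydroxy ketone comes from a metal-free catalytic oxidative desymmetrisation of all-cis meso-2,3-dimethylcyclohexane-1,4-diol, obtained by hydrogenating 2,3-dimethylhydroquinone (ring B is the former arene).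
- The acid comes from a Shi epoxide of a skipped dienoate by vinylogous epoxide opening; the dienoate is assembled from but-1-yne, a methyl group and ethyl 4-bromocrotonate.
- Ring order: ring B first (arene), then ring A (Robinson); no protecting groups.

Assumption: compounds 1, 4, 10 and 11 are commercial, the two chiral organocatalysts (N-oxyl, L-series Shi ketone) are available or made separately, and locants in the Why lines are those of the names in the compound list.

**Route**

Step 1
Reactants: 1 2,3-dimethylbenzene-1,4-diol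
Product: 2 (1R,2S,3R,4S)-2,3-dimethylcyclohexane-1,4-diol (all-cis; meso)
Conditions: H2 (60 bar), 5% Rh/Al2O3, EtOH, 50 °C; recrystallise
Reagents that add atoms: none
Why: Heterogeneous arene hydrogenation over rhodium delivers all hydrogens to one face of the adsorbed ring, so both hydroxyls and both methyls end up cis and the product is the achiral meso diol (relative configuration only).

Step 2
Reactants: 2 (1R,2S,3R,4S)-2,3-dimethylcyclohexane-1,4-diol
Product: 3 (2S,3R,4S)-4-hydroxy-2,3-dimethylcyclohexan-1-one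
Conditions: chiral 4-aryl-1-methyl-2-azaadamantane N-oxyl (5 mol%, enantiomer that oxidises the (R)-carbinol), PhI(OAc)2 (1.05 equiv), CH2Cl2, −20 °C
Reagents that add atoms: none
Why: Proposed new method: the chiral oxoammonium ion formed from the C1-symmetric N-oxyl adds the alkoxide and removes the carbinol hydrogen by a Cope-type elimination whose transition state tells the CH(CH3) flank from the CH2 flank, so only the (R)-carbinol (C-1) of the meso diol is oxidised and the absolute configuration of the remaining carbinol (4S) and its methyl-bearing neighbour (3R) is fixed, with the minor enantiomer drained by faster over-oxidation to the dione; the closest known reaction type is chiral-nitroxyl oxidative kinetic resolution of secondary alcohols, not yet shown as a desymmetrisation of a meso cyclohexane-1,4-diol.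

Step 3
Reactants: 3 (2S,3R,4S)-4-hydroxy-2,3-dimethylcyclohexan-1-one; 4 but-3-en-2-one
Product: 8 (4aR,5R,6S)-6-hydroxy-4a,5-dimethyl-4,4a,5,6,7,8-hexahydronaphthalen-2(3H)-one, via N-benzyl imine 5 (not isolated), via Michael-adduct imine 6 (not isolated), via diketone 7 (not isolated)
Conditions: BnNH2 (1.05 equiv), 4 Å MS, toluene, 60 °C; 4 (1.5 equiv), THF, rt; aq. AcOH, rt; NaOMe (0.3 equiv), MeOH, 60 °C
Reagents that add atoms: none
Why: In this d'Angelo-type imine Michael reaction followed by Robinson aldol condensation, the more substituted secondary enamine adds to the enone through a cyclic aza-ene transition state on the face anti to the pseudoaxial C-3 methyl, so the new quaternary centre (4aR) keeps its methyl cis to the neighbouring methyl, and methoxide then closes ring A.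

Step 4
Reactants: 8 (4aR,5R,6S)-6-hydroxy-4a,5-dimethyl-4,4a,5,6,7,8-hexahydronaphthalen-2(3H)-one
Product: 9 (4aR,5R,6S)-6-hydroxy-4a,5-dimethyl-4,4a,5,6-tetrahydronaphthalen-2(3H)-one
Conditions: chloranil (1.3 equiv), t-BuOH, reflux
Reagents that add atoms: none
Why: Chloranil dehydrogenation of an enone through its dienol (hydride loss from the δ carbon) gives the linear dienone, as with 4-en-3-one steroids carrying free hydroxyls, and no stereocenter is touched.

Step 5
Reactants: 10 but-1-yne; 11 ethyl (2E)-4-bromobut-2-enoate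
Product: 13 ethyl (2E,5E)-6-methylocta-2,5-dienoate, via alkenylalane 12 (not isolated)
Conditions: Me3Al (2 equiv), Cp2ZrCl2 (20 mol%), CH2Cl2, 0 °C to rt; then 11, Pd(PPh3)4 (3 mol%), THF, 0 °C to rt
Reagents that add atoms: trimethylaluminium, C[Al](C)C
Why: Negishi zirconium-catalysed carboalumination adds CH3 and Al syn across the alkyne to give the (E)-alkenylalane, and palladium-catalysed allylic coupling with retention joins it to the CH2 terminus of the bromocrotonate, giving the (5E) skipped diene.

Step 6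
Reactants: 13 ethyl (2E,5E)-6-methylocta-2,5-dienoate
Product: 14 ethyl (2E)-4-[(2S,3S)-3-ethyl-3-methyloxiran-2-yl]but-2-enoate
Conditions: L-series Shi ketone (1,2:4,5-di-O-isopropylidene-β-L-erythro-2,3-hexodiulo-2,6-pyranose, 30 mol%), KHSO5 (as 2KHSO5·KHSO4·K2SO4), K2CO3, Bu4NHSO4, MeCN/(MeO)2CH2/aq. Na2B4O7 buffer (pH 10.5), 0 °C
Reagents that add atoms: potassium peroxymonosulfate, [K+].[O-]S(=O)(=O)OO
Why: In the Shi epoxidation the chiral dioxirane attacks only the electron-rich trisubstituted alkene through a spiro transition state, and the L-series ketone gives the (S,S)-epoxide, which fixes the future C-6 configuration because methyl and ethyl are told apart by the alkene geometry.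

Step 7
Reactants: 14 ethyl (2E)-4-[(2S,3S)-3-ethyl-3-methyloxiran-2-yl]but-2-enoate
Product: 16 (2E,4E,6S)-6-hydroxy-6-methylocta-2,4-dienoic acid, via ethyl ester 15 (not isolated)
Conditions: DBU (0.5 equiv), THF, rt; then LiOH (3 equiv), THF/H2O, rt; 1 M HCl to pH 4, 0 °C
Reagents that add atoms: lithium hydroxide, [Li+].[OH-]
Why: The base removes the γ proton of the enoate and the dienolate opens the epoxide by vinylogous E1cB elimination to the (4E)-dienyl tertiary alcohol with the C–O bond at the stereocenter untouched (6S retained), and saponification then gives the acid.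

Step 8
Reactants: 16 (2E,4E,6S)-6-hydroxy-6-methylocta-2,4-dienoic acid; 9 (4aR,5R,6S)-6-hydroxy-4a,5-dimethyl-4,4a,5,6-tetrahydronaphthalen-2(3H)-one
Product: 18 (1R,2S,8aR)-1,8a-dimethyl-6-oxo-1,2,6,7,8,8a-hexahydronaphthalen-2-yl (2E,4E,6S)-6-hydroxy-6-methylocta-2,4-dienoate, via mixed anhydride 17 (not isolated)
Conditions: 2,4,6-Cl3C6H2COCl (1.1 equiv), Et3N (2.5 equiv), THF, rt; then 9, DMAP (0.3 equiv), toluene, rt
Reagents that add atoms: none
Why: Yamaguchi esterification acylates the secondary allylic alcohol through the mixed anhydride and DMAP with retention at the carbinol carbon, while the tertiary alcohol of the acid is too hindered to react.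

Step 9
Reactants: 18 (1R,2S,8aR)-1,8a-dimethyl-6-oxo-1,2,6,7,8,8a-hexahydronaphthalen-2-yl (2E,4E,6S)-6-hydroxy-6-methylocta-2,4-dienoate
Product: 20 (1R,2S,7R,8aR)-7-hydroxy-1,8a-dimethyl-6-oxo-1,2,6,7,8,8a-hexahydronaphthalen-2-yl (2E,4E,6S)-6-hydroxy-6-methylocta-2,4-dienoate, via dilithium enolate 19 (not isolated)
Conditions: LiN(SiMe3)2 (2.3 equiv), THF, −78 °C; 2-(phenylsulfonyl)-3-phenyloxaziridine (1.3 equiv), −78 °C; AcOH
Reagents that add atoms: 2-(phenylsulfonyl)-3-phenyloxaziridine, O=S(=O)(c1ccccc1)N1OC1c1ccccc1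
Why: Kinetic α'-deprotonation gives the cross-conjugated enolate (the side chain has no enolisable hydrogen), and the Davis oxaziridine hydroxylates it on the face opposite the axial angular methyl, so the new hydroxyl is trans to that methyl (7R).

**Compound list**

1 | 2,3-dimethylbenzene-1,4-diol | Cc1c(O)ccc(O)c1C | starting material
2 | (1R,2S,3R,4S)-2,3-dimethylcyclohexane-1,4-diol (all-cis, meso) | O[C@H]1CC[C@@H](O)[C@@H](C)[C@H]1C | intermediate
3 | (2S,3R,4S)-4-hydroxy-2,3-dimethylcyclohexan-1-one | O[C@H]1CCC(=O)[C@@H](C)[C@H]1C | intermediate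
4 | but-3-en-2-one (methyl vinyl ketone) | CC(=O)C=C | starting material
5 | (1S,2R,3S)-4-(benzylimino)-2,3-dimethylcyclohexan-1-ol | O[C@H]1CCC(=NCc2ccccc2)[C@@H](C)[C@H]1C | intermediate
6 | 4-[(1R,5S,6R)-2-(benzylimino)-5-hydroxy-1,6-dimethylcyclohexyl]butan-2-one | O[C@H]1CCC(=NCc2ccccc2)[C@](C)(CCC(C)=O)[C@H]1C | intermediate
7 | (2R,3R,4S)-4-hydroxy-2,3-dimethyl-2-(3-oxobutyl)cyclohexan-1-one | O[C@H]1CCC(=O)[C@](C)(CCC(C)=O)[C@H]1C | intermediate
8 | (4aR,5R,6S)-6-hydroxy-4a,5-dimethyl-4,4a,5,6,7,8-hexahydronaphthalen-2(3H)-one | O[C@H]1CCC2=CC(=O)CC[C@]2(C)[C@H]1C | intermediate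
9 | (4aR,5R,6S)-6-hydroxy-4a,5-dimethyl-4,4a,5,6-tetrahydronaphthalen-2(3H)-one | O[C@H]1C=CC2=CC(=O)CC[C@]2(C)[C@H]1C | intermediate
10 | but-1-yne | CCC#C | starting material
11 | ethyl (2E)-4-bromobut-2-enoate | CCOC(=O)/C=C/CBr | starting material
12 | dimethyl[(1E)-2-methylbut-1-en-1-yl]alumane | CC/C(C)=C/[Al](C)C | intermediate
13 | ethyl (2E,5E)-6-methylocta-2,5-dienoate | CC/C(C)=C/C/C=C/C(=O)OCC | intermediate
14 | ethyl (2E)-4-[(2S,3S)-3-ethyl-3-methyloxiran-2-yl]but-2-enoate | CC[C@]1(C)O[C@H]1C/C=C/C(=O)OCC | intermediate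
15 | ethyl (2E,4E,6S)-6-hydroxy-6-methylocta-2,4-dienoate | CC[C@](C)(O)/C=C/C=C/C(=O)OCC | intermediate
16 | (2E,4E,6S)-6-hydroxy-6-methylocta-2,4-dienoic acid | CC[C@](C)(O)/C=C/C=C/C(=O)O | intermediate
17 | (2E,4E,6S)-6-hydroxy-6-methylocta-2,4-dienoic 2,4,6-trichlorobenzoic anhydride | CC[C@](C)(O)/C=C/C=C/C(=O)OC(=O)c1c(Cl)cc(Cl)cc1Cl | intermediate
18 | (1R,2S,8aR)-1,8a-dimethyl-6-oxo-1,2,6,7,8,8a-hexahydronaphthalen-2-yl (2E,4E,6S)-6-hydroxy-6-methylocta-2,4-dienoate | CC[C@](C)(O)/C=C/C=C/C(=O)O[C@H]1C=CC2=CC(=O)CC[C@]2(C)[C@H]1C | intermediate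
19 | dilithium salt of 18 (C-6/C-7 enolate of the ketone plus tertiary alkoxide) | CC[C@](C)([O-])/C=C/C=C/C(=O)O[C@H]1C=CC2=CC([O-])=CC[C@]2(C)[C@H]1C.[Li+].[Li+] | intermediate
20 | (1R,2S,7R,8aR)-7-hydroxy-1,8a-dimethyl-6-oxo-1,2,6,7,8,8a-hexahydronaphthalen-2-yl (2E,4E,6S)-6-hydroxy-6-methylocta-2,4-dienoate | CC[C@](C)(O)/C=C/C=C/C(=O)O[C@H]1C=CC2=CC(=O)[C@H](O)C[C@]2(C)[C@H]1C | target

**Step count and risks**

Total step count: 9. Longest linear sequence: 6 steps (1 → 2 → 3 → 8 → 9 → 18 → 20; steps 1, 2, 3, 4, 8, 9).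

Steps most likely to fail:

Step 2 (the proposed new desymmetrisation). The catalyst may not discriminate the two carbinols well enough, or over-oxidation to the dione may dominate. The fallback uses known enzymatic chemistry and sets out from 2. Both hydroxyls are acetylated (Ac2O, pyridine) to (1R,2S,3R,4S)-2,3-dimethylcyclohexane-1,4-diyl diacetate F1. A lipase selected for hydrolysis of the (R)-configured acetate in phosphate buffer gives (1S,2R,3S,4R)-4-hydroxy-2,3-dimethylcyclohexyl acetate F2. Dess–Martin oxidation of the free carbinol gives (1S,2R,3S)-2,3-dimethyl-4-oxocyclohexyl acetate F3, and K2CO3 in MeOH removes the acetate to return to the route at 3.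

Step 4 (chloranil dehydrogenation). The carbinol next to the δ carbon may slow hydride abstraction, or the hot acidic medium may damage the allylic alcohol formed. The fallback changes to a Saegusa–Ito oxidation and sets out from 8. TMSOTf and Et3N give the linear bis-silyl dienol ether (4aR,5R,6S)-4a,5-dimethyl-2,6-bis(trimethylsilyloxy)-3,4,4a,5,6,7-hexahydronaphthalene F4. Pd(OAc)2 in MeCN then gives (4aR,5R,6S)-4a,5-dimethyl-6-(trimethylsilyloxy)-4,4a,5,6-tetrahydronaphthalen-2(3H)-one F5 by palladation at the γ carbon and β-hydride elimination. Dilute aqueous acid removes the silyl ether and the route is rejoined at 9.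

Step 9 (late α'-hydroxylation). Deprotonation at the allylic ester-bearing carbon (ε to the ketone) or base damage to the dienoate could compete with the kinetic enolate. The fallback avoids strong base and sets out from 18. Mn(OAc)3 in refluxing benzene acetoxylates the α' position by a radical path to give (1R,2S,7R,8aR)-7-acetoxy-1,8a-dimethyl-6-oxo-1,2,6,7,8,8a-hexahydronaphthalen-2-yl (2E,4E,6S)-6-hydroxy-6-methylocta-2,4-dienoate F6. Brief K2CO3 in MeOH at 0 °C cleaves the activated α-acetoxy ketone acetate much faster than the hindered dienoate and equilibrates C-7 to the equatorial hydroxyl trans to the angular methyl, which returns to the route at 20.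

Further compounds
F1 | step 2 | (1R,2S,3R,4S)-2,3-dimethylcyclohexane-1,4-diyl diacetate | CC(=O)O[C@H]1CC[C@@H](OC(C)=O)[C@@H](C)[C@H]1C
F2 | step 2 | (1S,2R,3S,4R)-4-hydroxy-2,3-dimethylcyclohexyl acetate | CC(=O)O[C@H]1CC[C@@H](O)[C@@H](C)[C@H]1C
F3 | step 2 | (1S,2R,3S)-2,3-dimethyl-4-oxocyclohexyl acetate | CC(=O)O[C@H]1CCC(=O)[C@@H](C)[C@H]1C
F4 | step 4 | (4aR,5R,6S)-4a,5-dimethyl-2,6-bis(trimethylsilyloxy)-3,4,4a,5,6,7-hexahydronaphthalene | C[Si](C)(C)O[C@H]1CC=C2C=C(O[Si](C)(C)C)CC[C@]2(C)[C@H]1C
F5 | step 4 | (4aR,5R,6S)-4a,5-dimethyl-6-(trimethylsilyloxy)-4,4a,5,6-tetrahydronaphthalen-2(3H)-one | C[Si](C)(C)O[C@H]1C=CC2=CC(=O)CC[C@]2(C)[C@H]1C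
F6 | step 9 | (1R,2S,7R,8aR)-7-acetoxy-1,8a-dimethyl-6-oxo-1,2,6,7,8,8a-hexahydronaphthalen-2-yl (2E,4E,6S)-6-hydroxy-6-methylocta-2,4-dienoate | CC[C@](C)(O)/C=C/C=C/C(=O)O[C@H]1C=CC2=CC(=O)[C@H](OC(C)=O)C[C@]2(C)[C@H]1C
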